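How much target can you take from this flask, and when?

| setting | beta | theta | flask |
|---|---|---|---|
| starting material | 2 M | 2 M | 2.0 M |
| coupling partner | 0.30 equiv | 1.2 equiv | 0.600 equiv |
| remark | run made earlier | run made earlier |  |
| time |  |  | 15 d |

| run | time / d | target / % | starting material / % |
|---|---|---|---|
| beta | 0.167 | 23.6 | 74.9 |
| beta | 0.417 | 26.8 | 69.9 |
| beta | 1.04 | 24.8 | 69.0 |
| beta | 2.50 | 22.4 | 70.7 |
| beta | 6.00 | 18.7 | 70.3 |
| beta | 15.0 | 12.0 | 68.4 |
| theta | 0.167 | 38.1 | 56.3 |
| theta | 0.417 | 71.3 | 27.4 |
| theta | 1.04 | 86.5 | 2.8 |
| theta | 2.50 | 89.5 | 0.1 |
| theta | 6.00 | 83.0 | 0 |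
| theta | 15.0 | 82.4 | 0.8 |

(scatter of a reading: 1 percentage point)

* time, not beyond 15 d, at which the flask holds most target
* the amount of target, in percent of the starting material charged, at that time

- target is meant together with its crystals
- solid, in amounts per volume of the solution: crystals
- steps that have been proposed: starting material <-> tight pair; tight pair <-> loose pair; coupling partner + tight pair -> target; coupling partner + loose pair -> isomer of the product A; target <-> isomer of the product B; target -> over-reaction product; crystals <-> target

In the first instants both earlier runs burst: by 0.167 d, beta holds 74.9% starting material and theta, with 4.00 times the coupling partner, holds less, 56.3%.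

In the middle, beta stalls near 69.9% starting material, so its turnover matches its partner charge within the scatter, which reads as coupling partner being the limiting reagent. From this I carry one quantity, the yield per equivalent: peak target in a partner-short run, divided by the equivalents charged.

s = 26.8% / 0.30 equiv = 0.893

flask: s × 0.600 equiv = 53.6%

For the time, a first round: theta had burned as much starting material as this flask has partner for by 0.417 d at the latest. Going round again, partner thins towards the end, and beta took from 0.167 d to 0.417 d over its last portion, so I add that tail:

t = 0.417 d + 0.250 d = 0.667 d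

At the end, target declines: beta reads 12.0% and theta 82.4% at 15.0 d. So you should stop the flask early.

The forecast gives 52% at 0.7 d: “The flask should therefore peak early”.

The flask gives 54.3% at 0.646 d.

    starting material ⇌ tight pair (K = 0.00570, k = 0.160 h⁻¹)
    tight pair ⇌ loose pair (K = 0.110, k = 54.0 h⁻¹)
    coupling partner + tight pair → target (k = 100 L mol⁻¹ h⁻¹)
    coupling partner + loose pair → isomer of the product A (k = 34.0 L mol⁻¹ h⁻¹)
    target ⇌ isomer of the product B (K = 13.0, k = 0.110 h⁻¹)
    target → over-reaction product (k = 9.10 × 10⁻⁵ h⁻¹)
    crystals ⇌ target, rate k7*(cs7 - [target]) while solid is left; crystals form when [target] > cs7 (solubility = 25.0 mM, k = 3.70 h⁻¹)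

At that peak the flask holds 0.406% of its coupling partner beside 40.0% starting material. The largest single effect on the peak is the running short of coupling partner: the simulated run without it reaches 89.5% instead of 54.3%.

With 0.150 equiv of partner, s gives 13.4%; the computed best of that flask is 13.3%.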